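I read each flask at 3.0 h, so what I need is how many time constants of L's slow decline fit before that reading.

| setting | elm | gamma | eta | epsilon |
|---|---|---|---|---|
| L | 0.13 M | 0.12 M | 0.30 M | 1.0 M |
| X | 3.6 mM (held) | 3.6 mM (held) | 3.6 mM (held) | 3.6 mM (held) |
| remark | run made earlier |  |  |  |
| time |  | 3.0 h | 3.0 h | 3.0 h |

- elm (time / min: Q / %, L / %): 10.0: 3, 64; 20.0: 7, 53; 30.0: 12, 47; 40.0: 15, 44; 50.0: 22, 43; 60.0: 24, 38

(scatter of a reading: 1.5 percentage points)

1. [Q] at the end for gamma, eta, epsilon, in this order
2. the shape of the row from first to last (falls all the way / falls, then rises / rises, then falls / hardly changes / rises all the way)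

- at the start none of Z is dissolved
- candidate steps: Z + D -> Q; L -> D; X <-> Z; L + Z <-> G
- "hardly changes" means that all values lie within two and a half points (for a concentration: within two and a half percent of the largest)

In elm, L stands at 64% of its charge after 10.0 min, a drop I take as the binding L + Z <-> G, and then it sinks slowly. I call the clock the time constant of that slow decline, reckoned from the L readings at 30.0 min and 60.0 min: 141 min. The scatter of those two readings makes it uncertain by 23.9%. If Z stays near saturation, the decline is pseudo-first-order and the charge drops out of the clock. I therefore let the 76.0% of the charge that is not yet Q at 60.0 min shrink on this clock, which puts Q at 67.5% of the charge in each flask. My row is 0.0810 M, 0.203 M, 0.675 M.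

Now turn it round. By my estimate, for the row to hardly change, gas would have to deliver Z at no more than about 0.450 mM/min, the average that gamma's Q in my row takes up, with Z held in G not counted. Taken as Z bound, elm's first drop in L shows 4.68 mM/min, which is 1.02 decades higher, or ten times. Epsilon's Q in my row takes up 3.75 mM/min on average, again with Z held in G not counted, and elm's figure is 0.0962 decades above that, a thin margin in this estimate.

The forecast gives 0.07 M, 0.17 M and 0.5 M, and rises all the way. It warns that "the demand for Z may exceed gas supply". Its epsilon value is lower than mine.

The flasks give 0.0830 M, 0.211 M and 0.728 M, and rises all the way, which is 69.2%, 70.3% and 72.8% of the charges. Z + D → Q (k = 12.7 /M/min); L → D (k = 0.0120 /min); X ⇌ Z, rate k3*(csat - [Z]) (kL = 2.97 /min); L + Z ⇌ G (K = 173 /M, k = 21.5 /M/min)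

At 3.00 h in gamma, L goes to D at 0.16 of the forward rate of L + Z to G, that forward rate taken alone, with the way back not counted. On the clock's reckoning, gamma's L, falling from 30.3% at 1.50 h to 15.6% at 3.00 h, gives 136 min, while eta's L, falling from 30.0% to 15.1% over the same span, gives 131 min.

The earlier runs and the new flask are simulated from invented constants, noise included.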